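The bond to cut is the one between the peroxide oxygen and C3 in the 1,2-dioxane ring. C3 is the β-carbon of the γ-lactone carbonyl (C1), so the bicycle unravels, as in the presumed biosynthesis, to a butenolide (C2=C3) whose quaternary C4 carries a one-carbon arm (C5) ending in the tertiary C6 hydroperoxide. Releasing that hydroperoxide triggers a 6-exo oxa-Michael addition that closes the dioxane and, because the short tether reaches only one lactone face, sets C3 from C4 (cis fusion). C4 is bought as (S)-2-methylglycidol, the C6–OO bond comes from cobalt-catalysed hydroperoxysilylation of a 1,1-disubstituted alkene, and the oxidation-sensitive phenyldiene is attached last.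

Key step: step 6

Numbering used throughout: C1 lactone carbonyl, C2 lactone CH2, C3 CH bearing the peroxide oxygen, C4 quaternary carbon with methyl and lactone oxygen, C5 ring CH2, C6 quaternary peroxy carbon with methyl and side chain C7–C16 (C13=C14, C15=C16, phenyl on C16).

Assumption: capture of O2 by the acyclic tertiary C6 radical in step 5 is not expected to be face-selective, so 12 and 13 are carried as pairs of C6 epimers (the 6S epimer, which leads to the target, is the one drawn) and the 6S bicycle is isolated by chromatography in step 6.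

**Step 1**
Reactants: 1 tert-butyl[(6-bromohexyl)oxy]dimethylsilane; 2 2,3-dibromoprop-1-ene
Product: 4 tert-butyl[(8-bromonon-8-en-1-yl)oxy]dimethylsilane, via Grignard reagent 3 (not isolated)
Conditions: 1, Mg, THF, 40 °C; then CuI (5 mol %), 2, −20 °C to rt
Reagents that add atoms: none
Why: Copper-catalysed coupling of a primary alkyl Grignard reagent at the allylic C–Br bond of 2 (allylic substitution) should leave the vinylic bromide untouched, and no stereocenter is formed.

**Step 2**
Reactants: 4 tert-butyl[(8-bromonon-8-en-1-yl)oxy]dimethylsilane; 5 (S)-2-methylglycidol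
Product: 7 (2R)-11-[(tert-butyldimethylsilyl)oxy]-2-methyl-4-methylideneundecane-1,2-diol, via alkenyl Grignard reagent 6 (not isolated)
Conditions: 4 (2.3 equiv), Mg, THF, reflux; then CuI (10 mol %), 5, −30 to 0 °C; aqueous work-up
Reagents that add atoms: none
Why: Copper-catalysed SN2 opening of the 2,2-disubstituted epoxide at its unhindered CH2 terminus (the first equivalent of 6 only deprotonates the hydroxyl group) does not touch the quaternary carbinol carbon, so C4 comes from the chiral pool with its configuration intact (S in 5 becomes R in 7 only through the change in CIP priorities).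

**Step 3**
Reactants: 7 (2R)-11-[(tert-butyldimethylsilyl)oxy]-2-methyl-4-methylideneundecane-1,2-diol
Product: 8 (2R)-11-[(tert-butyldimethylsilyl)oxy]-2-hydroxy-2-methyl-4-methylideneundecanal
Conditions: SO3·pyridine, DMSO, i-Pr2NEt, CH2Cl2, 0 °C
Reagents that add atoms: none
Why: Parikh–Doering oxidation can act only on the primary hydroxyl group (the tertiary one has no carbinol hydrogen), and the quaternary α-carbon cannot epimerise.

**Step 4**
Reactants: 8 (2R)-11-[(tert-butyldimethylsilyl)oxy]-2-hydroxy-2-methyl-4-methylideneundecanal; 9 (triphenylphosphoranylidene)ketene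
Product: 11 (5R)-5-{9-[(tert-butyldimethylsilyl)oxy]-2-methylidenenonyl}-5-methylfuran-2(5H)-one, via ester ylide 10 (not isolated)
Conditions: toluene, 90 °C
Reagents that add atoms: none
Why: The tertiary hydroxyl group adds to the ketenylidene ylide to give the ester-stabilised phosphorane 10, which closes by intramolecular Wittig olefination onto the neighbouring aldehyde; the five-membered ring enforces the Z double bond and C4 is not involved.

**Step 5**
Reactants: 11 (5R)-5-{9-[(tert-butyldimethylsilyl)oxy]-2-methylidenenonyl}-5-methylfuran-2(5H)-one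
Product: 12 (5R)-5-{(2S)-9-[(tert-butyldimethylsilyl)oxy]-2-methyl-2-[(triethylsilyl)peroxy]nonyl}-5-methylfuran-2(5H)-one (formed together with its epimer at the peroxy carbon)
Conditions: Co(thd)2 (10 mol %, thd = 2,2,6,6-tetramethylheptane-3,5-dionate), O2 (1 atm), Et3SiH, ClCH2CH2Cl, rt
Reagents that add atoms: dioxygen O=O; triethylsilane CC[SiH](CC)CC
Why: Mukaiyama–Isayama hydroperoxysilylation with the divalent cobalt diketonate: hydrogen-atom transfer from a cobalt hydride to the CH2 terminus of the electron-rich 1,1-disubstituted alkene gives the tertiary C6 radical, which is trapped by O2 and silylated, while the electron-poor 1,2-disubstituted butenolide double bond should react far more slowly; C6 is created here without useful facial bias (planar acyclic radical), so both epimers are carried on.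

**Step 6**
Reactants: 12 (5R)-5-{(2S)-9-[(tert-butyldimethylsilyl)oxy]-2-methyl-2-[(triethylsilyl)peroxy]nonyl}-5-methylfuran-2(5H)-one
Product: 14 (3S,4aR,7aR)-3-(7-hydroxyheptyl)-3,4a-dimethyltetrahydro-3H-furo[3,2-c][1,2]dioxin-6(4H)-one, via hydroperoxide 13 (not isolated)
Conditions: HCl (1 % in MeOH), 0 °C to rt; evaporate; Et2NH (0.3 equiv), CF3CH2OH, rt; SiO2 chromatography (removal of the C6 epimer)
Reagents that add atoms: none
Why: Acidic methanol first strips both silyl groups to give hydroperoxide 13; diethylamine in trifluoroethanol then forms a low equilibrium concentration of the peroxy anion, whose terminal oxygen adds to C3, the β-carbon of the butenolide, and the resulting lactone enolate is protonated at C2 by the fluoroalcohol. This is the intramolecular oxa-Michael addition of a hydroperoxide to an α,β-unsaturated ester, a known way to 1,2-dioxanes under amine/fluoroalcohol conditions and the ring closure assumed in the biosynthesis of the plakortolides. The 1,2-dioxane closes in the 6-exo-trig mode (ring O–O–C6–C5–C4–C3, C2 left outside). The only new stereocenter, C3, is set by C4: the one-carbon tether C5 can deliver the peroxide only to the face of the planar butenolide on which it stands, so the two rings must be cis-fused and 4R gives 3R, whichever configuration C6 has. The step needs chemoselectivity for conjugate addition over lactone opening and over base-induced cleavage of the product peroxide, which the weak amine base and the acidic, non-nucleophilic solvent secure, and regioselectivity for C3, which is secured because attack at C2 would be a 7-endo addition to the α-carbon. Both C6 epimers of 13 cyclise, and the rigid 6S bicycle 14 is separated from its 6R epimer by chromatography at this stage.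

**Step 7**
Reactants: 14 (3S,4aR,7aR)-3-(7-hydroxyheptyl)-3,4a-dimethyltetrahydro-3H-furo[3,2-c][1,2]dioxin-6(4H)-one
Product: 15 7-[(3S,4aR,7aR)-3,4a-dimethyl-6-oxohexahydro-3H-furo[3,2-c][1,2]dioxin-3-yl]heptanal
Conditions: Dess–Martin periodinane, CH2Cl2, 0 °C to rt
Reagents that add atoms: none
Why: Dess–Martin oxidation of the primary alcohol runs under neutral, non-reducing conditions that the dialkyl peroxide and the lactone should tolerate, and no stereocenter is affected.

**Step 8**
Reactants: 15 7-[(3S,4aR,7aR)-3,4a-dimethyl-6-oxohexahydro-3H-furo[3,2-c][1,2]dioxin-3-yl]heptanal; 16 diethyl [(2E)-3-phenylprop-2-en-1-yl]phosphonate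
Product: 18 plakortolide Q, via lithiated phosphonate 17 (not isolated)
Conditions: 16 (1.2 equiv), LiN(SiMe3)2 (1.15 equiv), THF, −78 °C; then 15, −78 °C to rt
Reagents that add atoms: none
Why: Horner–Wadsworth–Emmons olefination with the allylic phosphonate anion should form C13=C14 with high E selectivity while the E C15=C16 bond is carried in from 16, and adding the aldehyde to the preformed anion (base in deficit to 16) at low temperature keeps free base away from the acidic C2 protons of the peroxylactone.

**Compound list**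

1 | tert-butyl[(6-bromohexyl)oxy]dimethylsilane | BrCCCCCCO[Si](C)(C)C(C)(C)C | starting material
2 | 2,3-dibromoprop-1-ene | C=C(Br)CBr | starting material
3 | {6-[(tert-butyldimethylsilyl)oxy]hexyl}magnesium bromide | Br[Mg]CCCCCCO[Si](C)(C)C(C)(C)C | intermediate
4 | tert-butyl[(8-bromonon-8-en-1-yl)oxy]dimethylsilane | C=C(Br)CCCCCCCO[Si](C)(C)C(C)(C)C | intermediate
5 | (S)-2-methylglycidol, [(2S)-2-methyloxiran-2-yl]methanol | C[C@]1(CO)CO1 | starting material
6 | {9-[(tert-butyldimethylsilyl)oxy]non-1-en-2-yl}magnesium bromide | C=C([Mg]Br)CCCCCCCO[Si](C)(C)C(C)(C)C | intermediate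
7 | (2R)-11-[(tert-butyldimethylsilyl)oxy]-2-methyl-4-methylideneundecane-1,2-diol | C[C@](O)(CO)CC(=C)CCCCCCCO[Si](C)(C)C(C)(C)C | intermediate
8 | (2R)-11-[(tert-butyldimethylsilyl)oxy]-2-hydroxy-2-methyl-4-methylideneundecanal | C[C@](O)(C=O)CC(=C)CCCCCCCO[Si](C)(C)C(C)(C)C | intermediate
9 | (triphenylphosphoranylidene)ketene | O=C=C=P(c1ccccc1)(c1ccccc1)c1ccccc1 | starting material
10 | (2R)-11-[(tert-butyldimethylsilyl)oxy]-2-methyl-4-methylidene-1-oxoundecan-2-yl (triphenyl-λ5-phosphanylidene)acetate | O=C[C@@](C)(CC(=C)CCCCCCCO[Si](C)(C)C(C)(C)C)OC(=O)C=P(c1ccccc1)(c1ccccc1)c1ccccc1 | intermediate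
11 | (5R)-5-{9-[(tert-butyldimethylsilyl)oxy]-2-methylidenenonyl}-5-methylfuran-2(5H)-one | C[C@]1(CC(=C)CCCCCCCO[Si](C)(C)C(C)(C)C)OC(=O)C=C1 | intermediate
12 | (5R)-5-{(2S)-9-[(tert-butyldimethylsilyl)oxy]-2-methyl-2-[(triethylsilyl)peroxy]nonyl}-5-methylfuran-2(5H)-one (epimer drawn; carried with its epimer at the peroxy carbon) | C[C@](OO[Si](CC)(CC)CC)(CCCCCCCO[Si](C)(C)C(C)(C)C)C[C@@]1(C)OC(=O)C=C1 | intermediate
13 | (5R)-5-[(2S)-2-hydroperoxy-9-hydroxy-2-methylnonyl]-5-methylfuran-2(5H)-one (epimer drawn; carried with its epimer at the peroxy carbon) | C[C@](OO)(CCCCCCCO)C[C@@]1(C)OC(=O)C=C1 | intermediate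
14 | (3S,4aR,7aR)-3-(7-hydroxyheptyl)-3,4a-dimethyltetrahydro-3H-furo[3,2-c][1,2]dioxin-6(4H)-one (cis-fused 1,2-dioxane/γ-lactone) | C[C@]1(CCCCCCCO)C[C@@]2(C)OC(=O)C[C@H]2OO1 | intermediate
15 | 7-[(3S,4aR,7aR)-3,4a-dimethyl-6-oxohexahydro-3H-furo[3,2-c][1,2]dioxin-3-yl]heptanal | C[C@]1(CCCCCCC=O)C[C@@]2(C)OC(=O)C[C@H]2OO1 | intermediate
16 | diethyl [(2E)-3-phenylprop-2-en-1-yl]phosphonate | CCOP(=O)(C/C=C/c1ccccc1)OCC | starting material
17 | lithium salt of the α-carbanion of 16 | [Li+].CCOP(=O)(OCC)[CH-]/C=C/c1ccccc1 | intermediate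
18 | plakortolide Q, (3S,4aR,7aR)-3,4a-dimethyl-3-[(7E,9E)-10-phenyldeca-7,9-dien-1-yl]tetrahydro-3H-furo[3,2-c][1,2]dioxin-6(4H)-one | C[C@]1(CCCCCC/C=C/C=C/c2ccccc2)C[C@@]2(C)OC(=O)C[C@H]2OO1 | target

**Count and risks**

Total step count: 8. Longest linear sequence: 8 steps (1 to 18).

Steps most likely to fail: step 6, step 5, step 8.

Step 6. The conjugate addition of the hindered tertiary peroxy anion to a β-carbon flanked by the quaternary C4 may stall or revert, and on long exposure to base the peroxide may fragment through deprotonation next to the O–O bond. The fallback closes the dioxane on an open-chain enoate and forms the lactone afterwards. It sets out from aldehyde 8: Wittig reaction with Ph3P=CHCO2Me (CH2Cl2, rt) should give methyl (2E,4R)-13-[(tert-butyldimethylsilyl)oxy]-4-hydroxy-4-methyl-6-methylidenetridec-2-enoate F1, which cannot lactonise. Hydroperoxysilylation as in step 5 gives the silyl peroxide F2. HCl/MeOH releases the hydroperoxide F3, which Et2NH/CF3CH2OH cyclises 6-exo to the monocyclic dioxane hydroxy ester F4. In F4 the chair with equatorial acetate arm at C3, axial C4 hydroxyl and equatorial C4 methyl should be preferred, and this C3 epimer is the one that lactonises (PPTS, CH2Cl2) to the cis-fused 14. The other C3 epimer is returned through retro-addition under the amine. The route is rejoined at 14.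

Step 5. Hydrogen-atom transfer to the conjugated C2=C3 bond of the butenolide may compete with transfer to the isolated alkene, and the peroxy intermediate may be over-reduced to the tertiary alcohol. The fallback runs the hydroperoxysilylation before the Michael acceptor exists. It sets out from diol 7: the same Co(thd)2/O2/Et3SiH conditions act on the only alkene present to give the silylperoxy diol F5. Parikh–Doering oxidation gives the silylperoxy hydroxy aldehyde F6. Ylide 9 (THF, 65 °C) then gives, through the ester ylide F7, the butenolide silyl peroxide 12, where the route is rejoined.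

Step 8. The phosphonate carbanion may deprotonate C2 of the peroxylactone, with β-elimination of the peroxide from C3, or attack the O–O bond. The fallback builds C13=C14 before the peroxide exists and ends with a base-free palladium coupling. It sets out from butenolide 11: HF·pyridine (THF) gives the primary alcohol F8, Dess–Martin oxidation gives the aldehyde F9, and Takai olefination (CrCl2, CHI3, THF) gives the (E)-alkenyl iodide F10. Its 1,2-disubstituted, electron-poor double bond should not compete in the hydrogen-atom transfer step. Hydroperoxysilylation as in step 5 gives the silyl peroxide F11. HCl/MeOH then Et2NH/CF3CH2OH give, through the hydroperoxide F12, the bicyclic alkenyl iodide F13 (C6 epimer removed as in step 6). Stille coupling with tributyl[(E)-2-phenylethenyl]stannane (Pd2(dba)3, dba = dibenzylideneacetone, AsPh3, DMF, rt; zerovalent palladium, no base) should give 18 with both alkene geometries retained.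

**Further compounds**

F1 | step 6 | methyl (2E,4R)-13-[(tert-butyldimethylsilyl)oxy]-4-hydroxy-4-methyl-6-methylidenetridec-2-enoate | COC(=O)/C=C/[C@](C)(O)CC(=C)CCCCCCCO[Si](C)(C)C(C)(C)C
F2 | step 6 | methyl (2E,4R,6S)-13-[(tert-butyldimethylsilyl)oxy]-4-hydroxy-4,6-dimethyl-6-[(triethylsilyl)peroxy]tridec-2-enoate | COC(=O)/C=C/[C@](C)(O)C[C@@](C)(OO[Si](CC)(CC)CC)CCCCCCCO[Si](C)(C)C(C)(C)C
F3 | step 6 | methyl (2E,4R,6S)-6-hydroperoxy-4,13-dihydroxy-4,6-dimethyltridec-2-enoate | COC(=O)/C=C/[C@](C)(O)C[C@@](C)(OO)CCCCCCCO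
F4 | step 6 | methyl 2-[(3R,4R,6S)-4-hydroxy-6-(7-hydroxyheptyl)-4,6-dimethyl-1,2-dioxan-3-yl]acetate | C[C@]1(CCCCCCCO)C[C@@](C)(O)[C@@H](CC(=O)OC)OO1
F5 | step 5 | (2R,4S)-11-[(tert-butyldimethylsilyl)oxy]-2,4-dimethyl-4-[(triethylsilyl)peroxy]undecane-1,2-diol | C[C@](O)(CO)C[C@@](C)(OO[Si](CC)(CC)CC)CCCCCCCO[Si](C)(C)C(C)(C)C
F6 | step 5 | (2R,4S)-11-[(tert-butyldimethylsilyl)oxy]-2-hydroxy-2,4-dimethyl-4-[(triethylsilyl)peroxy]undecanal | C[C@](O)(C=O)C[C@@](C)(OO[Si](CC)(CC)CC)CCCCCCCO[Si](C)(C)C(C)(C)C
F7 | step 5 | (2R,4S)-11-[(tert-butyldimethylsilyl)oxy]-2,4-dimethyl-1-oxo-4-[(triethylsilyl)peroxy]undecan-2-yl (triphenyl-λ5-phosphanylidene)acetate | O=C[C@@](C)(C[C@@](C)(OO[Si](CC)(CC)CC)CCCCCCCO[Si](C)(C)C(C)(C)C)OC(=O)C=P(c1ccccc1)(c1ccccc1)c1ccccc1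
F8 | step 8 | (5R)-5-(9-hydroxy-2-methylidenenonyl)-5-methylfuran-2(5H)-one | C[C@]1(CC(=C)CCCCCCCO)OC(=O)C=C1
F9 | step 8 | 9-[(2R)-2-methyl-5-oxo-2,5-dihydrofuran-2-yl]-8-methylidenenonanal | C[C@]1(CC(=C)CCCCCCC=O)OC(=O)C=C1
F10 | step 8 | (5R)-5-[(9E)-10-iodo-2-methylidenedec-9-en-1-yl]-5-methylfuran-2(5H)-one | C[C@]1(CC(=C)CCCCCC/C=C/I)OC(=O)C=C1
F11 | step 8 | (5R)-5-{(2S,9E)-10-iodo-2-methyl-2-[(triethylsilyl)peroxy]dec-9-en-1-yl}-5-methylfuran-2(5H)-one | C[C@](OO[Si](CC)(CC)CC)(CCCCCC/C=C/I)C[C@@]1(C)OC(=O)C=C1
F12 | step 8 | (5R)-5-[(2S,9E)-2-hydroperoxy-10-iodo-2-methyldec-9-en-1-yl]-5-methylfuran-2(5H)-one | C[C@](OO)(CCCCCC/C=C/I)C[C@@]1(C)OC(=O)C=C1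
F13 | step 8 | (3S,4aR,7aR)-3-[(7E)-8-iodooct-7-en-1-yl]-3,4a-dimethyltetrahydro-3H-furo[3,2-c][1,2]dioxin-6(4H)-one | C[C@]1(CCCCCC/C=C/I)C[C@@]2(C)OC(=O)C[C@H]2OO1
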